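**Strategy**

The route rests on opening ring A at the C1–C2 bond (drimane numbering). The key step is a redox-neutral hydrogen-borrowing annulation: an iridium catalyst dehydrogenates the C1 neopentyl alcohol on C10, the C2 methyl group of the C3 methyl ketone condenses with the aldehyde, and the borrowed hydrogen saturates the enone, closing ring A as its 4,4-dimethyl-3-ketone in one operation. It exploits the two quaternary carbons C4 and C10 that flank the C3–C2–C1 unit: only C2 can enolise and C1 cannot. The precursor is a ring-B cyclohexene carrying C5, C9 and C10, built by a Diels–Alder reaction and an Ireland–Claisen rearrangement.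

Key step: step 7

Assumption (remark on the chemistry): drimane numbering is used throughout (C1–C10 decalin carbons, C11 the CH2O carbon on C9, C12 the exocyclic methylene carbon on C8); the (R,R) antipode of the diol catalyst in step 2 is assumed to deliver the (1R,6R) adduct, and its mirror image is used if the sense of induction proves opposite.

**Route**

Step 1
Reactants: 1 (tert-butyldimethylsilyloxy)acetaldehyde; 2 2-(triphenylphosphoranylidene)propanal
Product: 3 (E)-4-(tert-butyldimethylsilyloxy)-2-methylbut-2-enal
Conditions: toluene, 80 °C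
Reagents that add atoms: none
Why: Wittig olefination with a formyl-stabilised ylide should give the (E)-trisubstituted enal selectively, and this geometry later places the C10 methyl group cis to the C9 CH2O substituent.

Step 2
Reactants: 3 (E)-4-(tert-butyldimethylsilyloxy)-2-methylbut-2-enal; 4 (E)-3-(tert-butyldimethylsilyloxy)-N,N-dimethylbuta-1,3-dien-1-amine
Product: 6 (1R,6R)-6-[(tert-butyldimethylsilyloxy)methyl]-1-methyl-4-oxocyclohex-2-ene-1-carbaldehyde, via amino cycloadduct 5 (not isolated)
Conditions: (R,R)-1-naphthyl-TADDOL (20 mol %), toluene, −40 °C; then 0.5 M HCl, THF, 0 °C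
Reagents that add atoms: none
Why: Hydrogen-bond-catalysed asymmetric Diels–Alder reaction in which the amino terminus of the diene should bond to the formyl-bearing carbon (C10) and the CH2 terminus to C9, the E geometry of 3 fixes methyl cis to CH2OTBS, the chiral diol bound to the formyl oxygen shields one enal face and so sets the absolute configuration of C9 and C10, and dilute acid then hydrolyses the silyl enol ether and eliminates dimethylamine to give the enone.

Step 3
Reactants: 6 (1R,6R)-6-[(tert-butyldimethylsilyloxy)methyl]-1-methyl-4-oxocyclohex-2-ene-1-carbaldehyde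
Product: 7 (1S,4R,5R)-5-[(tert-butyldimethylsilyloxy)methyl]-4-(hydroxymethyl)-4-methylcyclohex-2-en-1-ol
Conditions: LiAlH4, Et2O, −78 °C
Reagents that add atoms: none
Why: Hydride 1,2-reduction of both carbonyl groups, in which axial delivery to the enone carbonyl, as in the reduction of 5-substituted cyclohexenones, should place the new C7 hydroxyl equatorial and cis to the C9 CH2OTBS group.

Step 4
Reactants: 7 (1S,4R,5R)-5-[(tert-butyldimethylsilyloxy)methyl]-4-(hydroxymethyl)-4-methylcyclohex-2-en-1-ol; 8 isobutyric anhydride
Product: 9 (1S,4R,5R)-5-[(tert-butyldimethylsilyloxy)methyl]-4-(isobutyryloxymethyl)-4-methylcyclohex-2-en-1-yl isobutyrate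
Conditions: Et3N, DMAP (cat.), CH2Cl2, rt
Reagents that add atoms: none
Why: DMAP-catalysed acylation of both hydroxyl groups places the isobutyrate that carries C3, C4 and the gem-dimethyl group on the allylic C7 oxygen and at the same time masks the C1 alcohol.

Step 5
Reactants: 9 (1S,4R,5R)-5-[(tert-butyldimethylsilyloxy)methyl]-4-(isobutyryloxymethyl)-4-methylcyclohex-2-en-1-yl isobutyrate
Product: 12 2-[(1S,5R,6R)-5-[(tert-butyldimethylsilyloxy)methyl]-6-(isobutyryloxymethyl)-6-methylcyclohex-2-en-1-yl]-2-methylpropanoic acid, via bis(silyl ketene acetal) 10 (not isolated), via silyl ester 11 (not isolated)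
Conditions: LiN(i-Pr)2 (2.6 equiv), Me3SiCl, THF, −78 °C, then 65 °C; aq. HCl work-up
Reagents that add atoms: none
Why: Ireland–Claisen rearrangement in which the silyl ketene acetal of the allylic ester should undergo a suprafacial [3,3] shift that forms the C4–C5 bond on the face of the former C7–O bond (1,3-chirality transfer, so C5 is set with C4 cis to the C10 methyl group), creates the quaternary C4 and moves the alkene to C6=C7, while the ketene acetal of the non-allylic ester reverts to the ester on work-up.

Step 6
Reactants: 12 2-[(1S,5R,6R)-5-[(tert-butyldimethylsilyloxy)methyl]-6-(isobutyryloxymethyl)-6-methylcyclohex-2-en-1-yl]-2-methylpropanoic acid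
Product: 13 3-[(1S,5R,6R)-5-[(tert-butyldimethylsilyloxy)methyl]-6-(hydroxymethyl)-6-methylcyclohex-2-en-1-yl]-3-methylbutan-2-one
Conditions: MeLi (5 equiv), Et2O, 0 °C to rt; then H2O
Reagents that add atoms: methyllithium, [Li]C
Why: Addition of methyllithium to the lithium carboxylate stops at the dilithium gem-diolate and gives the methyl ketone (C2) on work-up, while the same reagent cleaves the C1 isobutyrate to the free alcohol, and no stereocenter is touched because C4 is quaternary.

Step 7
Reactants: 13 3-[(1S,5R,6R)-5-[(tert-butyldimethylsilyloxy)methyl]-6-(hydroxymethyl)-6-methylcyclohex-2-en-1-yl]-3-methylbutan-2-one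
Product: 16 (5S,9R,10R)-11-(tert-butyldimethylsilyloxy)-12-nordrim-6-en-3-one, via keto aldehyde 14 (not isolated), via enone 15 (not isolated)
Conditions: [Cp*IrCl2]2 (2.5 mol %), KOH (0.3 equiv), toluene, 110 °C, sealed tube
Reagents that add atoms: none
Why: The trivalent iridium catalyst should dehydrogenate the C1 neopentyl alcohol to aldehyde 14 and hold the hydrogen as an iridium hydride, base then effects the intramolecular aldol condensation of the C2 methyl group onto C1 to give enone 15, and the hydride returns the hydrogen to the C1=C2 bond to give ketone 16 with water as the only by-product. The closest known reaction type is the hydrogen-borrowing α-alkylation of ketones with primary alcohols, including its ring-closing variants that form cyclohexanes. Ring A closes by a 6-(enolexo)-exo-trig aldol addition followed by E1cB dehydration. No new stereocenter is formed, since C5 and C10 are already fixed with C1 and C4 trans on ring B, so only the trans-decalin can result, and C3 is set afterwards in step 8. The step needs enolisation at C2 only and no reduction of the C6=C7 alkene. The quaternary C4 leaves the methyl group as the only acidic position, the quaternary C10 makes the aldehyde non-enolisable, and the iridium hydride reduces the conjugated enone but not an isolated disubstituted alkene.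

Step 8
Reactants: 16 (5S,9R,10R)-11-(tert-butyldimethylsilyloxy)-12-nordrim-6-en-3-one
Product: 17 (3S,5S,9R,10R)-11-(tert-butyldimethylsilyloxy)-12-nordrim-6-en-3-ol
Conditions: LiBH(s-Bu)3, THF, −78 °C; then H2O
Reagents that add atoms: none
Why: Ketone reduction with a bulky trialkylborohydride, which should attack from the equatorial direction to avoid the axial hydrogens at C1 and C5 and so give the axial C3 alcohol (OH trans to the C10 methyl group), as is usual for 4,4-dimethyl-3-ketones of trans-decalins.

Step 9
Reactants: 17 (3S,5S,9R,10R)-11-(tert-butyldimethylsilyloxy)-12-nordrim-6-en-3-ol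
Product: 19 (3S,5S,9R,10R)-11-(tert-butyldimethylsilyloxy)-3-hydroxy-12-nordrim-6-en-8-one, via allylic peroxide 18 (not isolated)
Conditions: Rh2(cap)4 (dirhodium tetrakis(caprolactamate), 1 mol %), t-BuOOH (70 % aq.), 1,2-dichloroethane, 40 °C
Reagents that add atoms: tert-butyl hydroperoxide, CC(C)(C)OO
Why: Radical allylic C–H oxidation by tert-butylperoxyl radicals, in which hydrogen abstraction from the accessible C8 methylene (the tertiary C5–H lies between two quaternary carbons) and collapse of the mixed peroxide should give the C6=C7–C8=O enone, free hydroxyl groups being tolerated in related steroid oxidations.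

Step 10
Reactants: 19 (3S,5S,9R,10R)-11-(tert-butyldimethylsilyloxy)-3-hydroxy-12-nordrim-6-en-8-one
Product: 20 (3S,5S,9R,10R)-11-(tert-butyldimethylsilyloxy)drima-6,8(12)-dien-3-ol
Conditions: Ph3PCH3Br, KOt-Bu (3 equiv each), THF, 0 °C to rt
Reagents that add atoms: methyltriphenylphosphonium bromide, C[P+](c1ccccc1)(c1ccccc1)c1ccccc1.[Br-]
Why: Wittig methylenation of the enone carbonyl should give the exocyclic diene, the ylide being used in excess because the free C3 hydroxyl is deprotonated, and C9 has no driving force to epimerise because its CH2OTBS group is already equatorial.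

Step 11
Reactants: 20 (3S,5S,9R,10R)-11-(tert-butyldimethylsilyloxy)drima-6,8(12)-dien-3-ol
Product: 21 (3S,5S,9R,10R)-drima-6,8(12)-diene-3,11-diol
Conditions: Bu4NF, THF, rt
Reagents that add atoms: none
Why: Fluoride-mediated desilylation should free the primary C11 alcohol without touching the diene or the C3 carbinol.

Step 12
Reactants: 21 (3S,5S,9R,10R)-drima-6,8(12)-diene-3,11-diol; 22 7-hydroxycoumarin (umbelliferone)
Product: 23 7-{[(3S,5S,9R,10R)-3-hydroxydrima-6,8(12)-dien-11-yl]oxy}coumarin (CNP0259618.1)
Conditions: PPh3, diisopropyl azodicarboxylate, THF, 0 °C to rt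
Reagents that add atoms: none
Why: Mitsunobu etherification in which the acidic phenol should displace the oxyphosphonium of the primary C11 alcohol, while the axial C3 hydroxyl next to the quaternary C4 is too hindered to react.

**Compound list**

1 | (tert-butyldimethylsilyloxy)acetaldehyde | O=CCO[Si](C)(C)C(C)(C)C | starting material
2 | 2-(triphenylphosphoranylidene)propanal | CC(C=O)=P(c1ccccc1)(c1ccccc1)c1ccccc1 | starting material
3 | (E)-4-(tert-butyldimethylsilyloxy)-2-methylbut-2-enal | O=C/C(C)=C/CO[Si](C)(C)C(C)(C)C | intermediate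
4 | (E)-3-(tert-butyldimethylsilyloxy)-N,N-dimethylbuta-1,3-dien-1-amine | CN(C)/C=C/C(=C)O[Si](C)(C)C(C)(C)C | starting material
5 | Diels–Alder adduct: 4-(tert-butyldimethylsilyloxy)-6-[(tert-butyldimethylsilyloxy)methyl]-2-(dimethylamino)-1-methylcyclohex-3-ene-1-carbaldehyde, methyl cis to CH2OTBS, epimer mixture at the amino-bearing carbon | CN(C)C1C=C(O[Si](C)(C)C(C)(C)C)C[C@@H](CO[Si](C)(C)C(C)(C)C)[C@]1(C)C=O | intermediate
6 | (1R,6R)-6-[(tert-butyldimethylsilyloxy)methyl]-1-methyl-4-oxocyclohex-2-ene-1-carbaldehyde | O=C1C=C[C@@](C)(C=O)[C@H](CO[Si](C)(C)C(C)(C)C)C1 | intermediate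
7 | (1S,4R,5R)-5-[(tert-butyldimethylsilyloxy)methyl]-4-(hydroxymethyl)-4-methylcyclohex-2-en-1-ol | O[C@@H]1C=C[C@@](C)(CO)[C@H](CO[Si](C)(C)C(C)(C)C)C1 | intermediate
8 | isobutyric anhydride | CC(C)C(=O)OC(=O)C(C)C | starting material
9 | (1S,4R,5R)-5-[(tert-butyldimethylsilyloxy)methyl]-4-(isobutyryloxymethyl)-4-methylcyclohex-2-en-1-yl isobutyrate | CC(C)C(=O)O[C@@H]1C=C[C@@](C)(COC(=O)C(C)C)[C@H](CO[Si](C)(C)C(C)(C)C)C1 | intermediate
10 | bis(trimethylsilyl ketene acetal) of 9 | CC(C)=C(O[Si](C)(C)C)O[C@@H]1C=C[C@@](C)(COC(O[Si](C)(C)C)=C(C)C)[C@H](CO[Si](C)(C)C(C)(C)C)C1 | intermediate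
11 | trimethylsilyl ester of acid 12 that still carries the ketene acetal on the C1 oxygen | C[Si](C)(C)OC(=O)C(C)(C)[C@H]1C=CC[C@@H](CO[Si](C)(C)C(C)(C)C)[C@]1(C)COC(O[Si](C)(C)C)=C(C)C | intermediate
12 | 2-[(1S,5R,6R)-5-[(tert-butyldimethylsilyloxy)methyl]-6-(isobutyryloxymethyl)-6-methylcyclohex-2-en-1-yl]-2-methylpropanoic acid | OC(=O)C(C)(C)[C@H]1C=CC[C@@H](CO[Si](C)(C)C(C)(C)C)[C@]1(C)COC(=O)C(C)C | intermediate
13 | 3-[(1S,5R,6R)-5-[(tert-butyldimethylsilyloxy)methyl]-6-(hydroxymethyl)-6-methylcyclohex-2-en-1-yl]-3-methylbutan-2-one | CC(=O)C(C)(C)[C@H]1C=CC[C@@H](CO[Si](C)(C)C(C)(C)C)[C@]1(C)CO | intermediate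
14 | keto aldehyde: compound 13 with its CH2OH group oxidised to CHO | CC(=O)C(C)(C)[C@H]1C=CC[C@@H](CO[Si](C)(C)C(C)(C)C)[C@]1(C)C=O | intermediate
15 | (5S,9R,10R)-11-(tert-butyldimethylsilyloxy)-12-nordrima-1,6-dien-3-one | C1C=C[C@@H]2C(C)(C)C(=O)C=C[C@@]2(C)[C@@H]1CO[Si](C)(C)C(C)(C)C | intermediate
16 | (5S,9R,10R)-11-(tert-butyldimethylsilyloxy)-12-nordrim-6-en-3-one | C1C=C[C@@H]2C(C)(C)C(=O)CC[C@@]2(C)[C@@H]1CO[Si](C)(C)C(C)(C)C | intermediate
17 | (3S,5S,9R,10R)-11-(tert-butyldimethylsilyloxy)-12-nordrim-6-en-3-ol | C1C=C[C@@H]2C(C)(C)[C@@H](O)CC[C@@]2(C)[C@@H]1CO[Si](C)(C)C(C)(C)C | intermediate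
18 | C8 tert-butylperoxy derivative of 17, epimer mixture at C8 | CC(C)(C)OOC1C=C[C@@H]2C(C)(C)[C@@H](O)CC[C@@]2(C)[C@@H]1CO[Si](C)(C)C(C)(C)C | intermediate
19 | (3S,5S,9R,10R)-11-(tert-butyldimethylsilyloxy)-3-hydroxy-12-nordrim-6-en-8-one | O=C1C=C[C@@H]2C(C)(C)[C@@H](O)CC[C@@]2(C)[C@@H]1CO[Si](C)(C)C(C)(C)C | intermediate
20 | (3S,5S,9R,10R)-11-(tert-butyldimethylsilyloxy)drima-6,8(12)-dien-3-ol | C=C1C=C[C@@H]2C(C)(C)[C@@H](O)CC[C@@]2(C)[C@@H]1CO[Si](C)(C)C(C)(C)C | intermediate
21 | (3S,5S,9R,10R)-drima-6,8(12)-diene-3,11-diol | C=C1C=C[C@@H]2C(C)(C)[C@@H](O)CC[C@@]2(C)[C@@H]1CO | intermediate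
22 | 7-hydroxycoumarin (umbelliferone) | Oc1ccc2ccc(=O)oc2c1 | starting material
23 | 7-{[(3S,5S,9R,10R)-3-hydroxydrima-6,8(12)-dien-11-yl]oxy}coumarin (CNP0259618.1) | C=C1C=C[C@@H]2C(C)(C)[C@@H](O)CC[C@@]2(C)[C@@H]1COc1ccc2ccc(=O)oc2c1 | target

**Step count and risks**

Total step count: 12. Longest linear sequence: 12 steps (from 1 to 23).

Steps most likely to fail:

Step 2. The trisubstituted enal may react too slowly under hydrogen-bond catalysis, so that the uncatalysed background cycloaddition erodes the facial selectivity. The fallback sets out from enal 3: a cationic chiral B-aryl oxazaborolidine activated by triflimide (a strong chiral boron Lewis acid) catalyses the Diels–Alder reaction with 2-(trimethylsilyloxy)buta-1,3-diene, which should give the silyl enol ether aldehyde F1. Saegusa–Ito dehydrogenation with Pd(OAc)2 in MeCN then introduces the C5=C6 bond and comes back to the route at formyl enone 6.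

Step 7. The iridium hydride may be consumed unproductively (transfer hydrogenation of the methyl ketone, migration of the ring alkene), so that the cycle stalls at the aldehyde or enone stage. The fallback sets out from hydroxy ketone 13 and separates the three events: oxidation with the periodinane DMP gives keto aldehyde 14, KOH in MeOH effects the aldol condensation to enone 15, and conjugate reduction with the copper hydride [(Ph3P)CuH]6 comes back to the route at ketone 16.

Step 9. Hydrogen abstraction at the tertiary allylic C5–H, oxygen delivery to the C6 end of the allyl radical (a transposed enone) or oxidation of the C3 carbinol may compete. The fallback sets out from alcohol 17 and uses a closed-shell ene and [2,3]-sigmatropic allylic hydroxylation with catalytic SeO2 and t-BuOOH in CH2Cl2, which keeps the alkene in place and should give the C8 allylic alcohol F2. MnO2, which oxidises only the allylic carbinol, then comes back to the route at enone 19.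

Further compounds
F1 | step 2 | (1R,6R)-6-[(tert-butyldimethylsilyloxy)methyl]-1-methyl-4-(trimethylsilyloxy)cyclohex-3-ene-1-carbaldehyde | C[Si](C)(C)OC1=CC[C@@](C)(C=O)[C@H](CO[Si](C)(C)C(C)(C)C)C1
F0 | step 7 | none | none
F2 | step 9 | (3S,5S,9R,10R)-11-(tert-butyldimethylsilyloxy)-12-nordrim-6-ene-3,8-diol, epimer mixture at C8 | OC1C=C[C@@H]2C(C)(C)[C@@H](O)CC[C@@]2(C)[C@@H]1CO[Si](C)(C)C(C)(C)C
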